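The numbers in the tables are calculated with made-up constants; scatter was added.

Compare the ends of your runs first: noon, charged with less reagent than dawn, keeps 16.5 % of target at 25.0 min, against 7.9 % in dawn. You wanted a quick number for two more flasks, so count the reagent.

in all of them: substrate 0.50 M
- dawn: reagent 1.3 M; free catalyst 5 mM; run made earlier
- noon: reagent 1.1 M; free catalyst 5 mM; run made earlier
- autumn: reagent 1.2 M; free catalyst 5 mM; run made earlier
- violet: reagent 1.00 M; free catalyst 5.0 mM; time 25 min
- grey: reagent 1.50 M; free catalyst 5.0 mM; time 25 min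

| run | time / min | target / % | catalyst intermediate A / % | substrate / % | catalyst intermediate B / % | over-reaction product / % |
|---|---|---|---|---|---|---|
| dawn | 2.00 | 21.6 | 0 | 68.9 | 0.6 | 8.4 |
| dawn | 6.00 | 30.6 | 0 | 30.2 | 0.4 | 39.0 |
| dawn | 12.0 | 24.2 | 0.1 | 6.7 | 0.2 | 68.9 |
| dawn | 20.0 | 11.9 | 0.3 | 1.3 | 0 | 86.5 |
| dawn | 25.0 | 7.9 | 0.2 | 0 | 0.2 | 91.7 |
| noon | 5.00 | 33.5 | 0 | 38.7 | 0.3 | 26.3 |
| noon | 10.0 | 32.9 | 0 | 13.8 | 0 | 52.9 |
| noon | 15.0 | 27.6 | 0.1 | 5.0 | 0.4 | 68.5 |
| noon | 20.0 | 21.7 | 0 | 1.3 | 0 | 76.6 |
| noon | 25.0 | 16.5 | 0.8 | 1.0 | 0.7 | 82.6 |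
| autumn | 2.00 | 22.0 | 0 | 70.2 | 0.9 | 6.9 |
| autumn | 4.00 | 30.3 | 0 | 46.8 | 0.7 | 22.5 |
| autumn | 8.00 | 31.8 | 0 | 20.1 | 0 | 47.8 |
| autumn | 12.0 | 28.3 | 0.3 | 8.0 | 0 | 65.2 |
| autumn | 25.0 | 11.5 | 0 | 1.0 | 0 | 88.0 |

(each reading ± 0.5 percentage points)

- on the list of suspects stand: substrate + free catalyst <-> catalyst intermediate A; reagent + catalyst intermediate A <-> catalyst intermediate B; catalyst intermediate B <-> released group + catalyst intermediate C; catalyst intermediate C -> free catalyst + target; reagent + target -> over-reaction product

- which of these there is most of at the end, counted by the substrate in it, violet (catalyst intermediate A / target / catalyst intermediate B / substrate / over-reaction product)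
- which of these there is most of at the end, counted by the substrate in it, grey (catalyst intermediate A / target / catalyst intermediate B / substrate / over-reaction product)
- how much there is at the end of the one of these that leads, in percent of the substrate charged: violet
- how much there is at the end of the one of these that leads, in percent of the substrate charged: grey

Each target took one reagent and each over-reaction product took two. Let p and o be the fractions of the substrate charge c held as target and over-reaction product. Then, leaving aside what the 5.0 mM of catalyst holds bound, reagent R = R₀ − c(p + 2o). In noon, R falls from 0.407 M to 0.277 M between 10.0 min and 15.0 min. Read the over-reaction constant from that interval: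

k = (rise of o per minute) / (mean p × mean R) = 0.00503 L mol⁻¹ s⁻¹

Now solve both ends and join them. At the front, autumn's substrate readings fall at 0.208 min⁻¹, so take all target as born at the mean arrival time t̄ = 4.80 min. For the tail, count the substrate as converted, which gives R = E + cp with excess E = R₀ − 2c. Violet's E is 0 M, so its tail runs on the tail clock τ = 1/(kc) = 6.63 min:

1/p = 1 + (t − t̄)/τ, so o = 75.3 %

Grey has E = 0.500 M, and the same equation integrates to:

p/(E + cp) = exp(−kE(t − t̄))/(E + c), so o = 97.6 %

Your forecast names over-reaction product for violet and over-reaction product for grey, at 75.5 % (72.5 % to 78.5 %) and 95.8 % (94.3 % to 97.3 %); for violet, its trend “extrapolates to the same value”. Mine is 75.3 % for violet, inside its range, and 97.6 % for grey, against its high end of 97.3 %, so mine parts from the forecast on grey.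

The flask gives over-reaction product in violet at 75.6 % and over-reaction product in grey at 96.2 %.

    substrate + free catalyst ⇌ catalyst intermediate A (K = 3.70 L mol⁻¹, k = 1.20 L mol⁻¹ s⁻¹)
    reagent + catalyst intermediate A ⇌ catalyst intermediate B (K = 4.60 L mol⁻¹, k = 3.30 L mol⁻¹ s⁻¹)
    catalyst intermediate B ⇌ released group + catalyst intermediate C (K = 0.600 M, k = 0.890 s⁻¹)
    catalyst intermediate C → free catalyst + target (k = 13.0 s⁻¹)
    reagent + target → over-reaction product (k = 0.00490 L mol⁻¹ s⁻¹)

In violet at 3.85 min, target is made 1.55 times faster than it is used, each step taken net, so the two ends of the reckoning overlap there. Put violet's 23.3 % of target back through the clock: it reads 21.8 min of tail, against 20.2 min reckoned. Then take the neighbour, the same flask as violet read at 10 min. The clock gives 44.0 % over-reaction product, and that flask holds 48.3 %.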